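**Retrosynthetic overview**

- Feature used: in the benzene ring (the only ring) the four adjacent carbons C3(OH)–C4(OH)–C5(CHO)–C6(OH) carry oxygen, oxygen, carbon, oxygen, the pattern of a squaric ester in which one alkoxy group has been replaced by carbon. C1 (bearing the side chain C1'–C12') and C2 (H) are a two-carbon alkene unit.
- Endgame simplification: C5–CHO is taken back to C5–CH2OMOM (through hydroquinone/quinone redox) and C4–OH to C4–O-iPr, giving a 4-isopropoxy-3-(MOM-oxymethyl)hydroquinone acid.
- Key disconnection: the ring is opened at C6–C1 (after retro-enolisation) to a 4-alkenyl-4-hydroxycyclobutenone. The benzene ring is therefore formed last, in one thermal 4π-opening/6π-closure cascade.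
- The cyclobutenone is cut between the carbinol carbon and the alkenyl carbon into 3-isopropoxy-4-(MOM-oxymethyl)cyclobutenedione (from diisopropyl squarate and MOMOCH2Li) and an (E)-vinyllithium that carries the acid as its lithium carboxylate.
- The (E)-iodo-diene acid comes from (2E,6E)-farnesyl acetate: terminal allylic oxidation to the 2-methyl-2-enoic acid, asymmetric hydrogenation to set C11' (S), then allyl–alkynyl coupling with ethynyltrimethylsilane and hydrozirconation–iodination.

Key step: step 13

Assumption: the (S)-H8-BINAP ruthenium diacetate of step 5 is taken to reduce the 2-methyl-2-enoic acid with the facial sense it shows for tiglic acid, giving the (2S) acid; the carbinol carbon of the cyclobutenone is formed as both epimers, which does not matter because it becomes an aromatic carbon.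

**Step 1**
Reactants: 1 diisopropyl squarate; 2 tributyl[(methoxymethoxy)methyl]stannane
Product: 6 3-isopropoxy-4-[(methoxymethoxy)methyl]cyclobut-3-ene-1,2-dione, via (methoxymethoxy)methyllithium 3 (not isolated), via lithium alkoxide 1,2-adduct 4 (not isolated), via tertiary trifluoroacetate 5 (not isolated)
Conditions: 2, n-BuLi, THF, −78 °C; add to 1, THF, −78 °C; (CF3CO)2O, −78 °C; aq. NH4Cl, −78 °C to rt
Reagents that add atoms: water, O
Why: Tin–lithium exchange gives the α-alkoxymethyllithium 3, which adds once to a squarate carbonyl, and trifluoroacetylation of 4, ionisation of 5 to the alkoxy-stabilised cyclobutenyl cation, hydration at the isopropoxy-bearing terminus and loss of isopropanol complete the standard organolithium addition–rearrangement route from squaric esters to 3-alkoxy-4-alkylcyclobutenediones.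

**Step 2**
Reactants: 7 (2E,6E)-farnesyl acetate
Product: 8 (2E,6E,10E)-12-hydroxy-3,7,11-trimethyldodeca-2,6,10-trien-1-yl acetate
Conditions: SeO2 (cat.), t-BuOOH, salicylic acid (cat.), CH2Cl2, rt
Reagents that add atoms: selenium dioxide SeO2, O=[Se]=O; tert-butyl hydroperoxide, CC(C)(C)OO
Why: Catalytic SeO2/t-BuOOH allylic oxidation (Riley oxidation; ene reaction then [2,3]-sigmatropic shift) attacks the terminal, most accessible trisubstituted alkene at its (E)-methyl group, so the primary allylic alcohol should form as the (10E) isomer, with unreacted 7 recycled and any over-oxidised aldehyde carried into step 3.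

**Step 3**
Reactants: 8 (2E,6E,10E)-12-hydroxy-3,7,11-trimethyldodeca-2,6,10-trien-1-yl acetate
Product: 9 (2E,6E,10E)-3,7,11-trimethyl-12-oxododeca-2,6,10-trien-1-yl acetate
Conditions: MnO2 (activated, excess), CH2Cl2, rt
Reagents that add atoms: none
Why: MnO2 oxidises allylic alcohols selectively, with retention of the (10E) geometry and without touching the acetate or the other alkenes.

**Step 4**
Reactants: 9 (2E,6E,10E)-3,7,11-trimethyl-12-oxododeca-2,6,10-trien-1-yl acetate
Product: 10 (2E,6E,10E)-12-acetoxy-2,6,10-trimethyldodeca-2,6,10-trienoic acid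
Conditions: NaClO2, NaH2PO4, 2-methyl-2-butene, t-BuOH/H2O, 0 °C to rt
Reagents that add atoms: sodium chlorite NaClO2, [Na+].[O-]Cl=O
Why: Pinnick (chlorite) oxidation converts the enal into the enoic acid without isomerising the (2E) alkene, the 2-methyl-2-butene scavenging the hypochlorous acid that would otherwise attack the other alkenes.

**Step 5**
Reactants: 10 (2E,6E,10E)-12-acetoxy-2,6,10-trimethyldodeca-2,6,10-trienoic acid
Product: 11 (2S,6E,10E)-12-acetoxy-2,6,10-trimethyldodeca-6,10-dienoic acid
Conditions: Ru(OAc)2[(S)-H8-BINAP] (cat.), H2 (about 2 atm), MeOH, rt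
Reagents that add atoms: none
Why: Carboxylate-directed asymmetric hydrogenation with a BINAP-type ruthenium dicarboxylate (Noyori-type) reduces only the alkene conjugated to the coordinating acid, the allylic acetate and the two isolated trisubstituted alkenes having no directing group, and the (S)-configured ligand should deliver hydrogen to the face that gives the (2S) centre, as it does for tiglic acid.

**Step 6**
Reactants: 11 (2S,6E,10E)-12-acetoxy-2,6,10-trimethyldodeca-6,10-dienoic acid
Product: 13 methyl (2S,6E,10E)-12-hydroxy-2,6,10-trimethyldodeca-6,10-dienoate, via acetoxy methyl ester 12 (not isolated)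
Conditions: TMSCHN2, toluene/MeOH, 0 °C; concentrate; K2CO3 (cat.), MeOH, rt
Reagents that add atoms: (trimethylsilyl)diazomethane, C[Si](C)(C)C=[N+]=[N-]
Why: Methylation of the acid by the diazoalkane followed by carbonate-catalysed transesterification of the primary allylic acetate to methanol should give the hydroxy ester in one flask, conditions under which the methyl ester is unchanged and C2 is not epimerised.

**Step 7**
Reactants: 13 methyl (2S,6E,10E)-12-hydroxy-2,6,10-trimethyldodeca-6,10-dienoate
Product: 14 methyl (2S,6E,10E)-12-bromo-2,6,10-trimethyldodeca-6,10-dienoate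
Conditions: CBr4, PPh3, CH2Cl2, 0 °C; used crude
Reagents that add atoms: carbon tetrabromide, BrC(Br)(Br)Br
Why: Appel bromination proceeds by SN2 displacement of the alkoxyphosphonium at the primary allylic carbon, without allylic transposition or loss of the (10E) geometry at 0 °C.

**Step 8**
Reactants: 14 methyl (2S,6E,10E)-12-bromo-2,6,10-trimethyldodeca-6,10-dienoate; 15 ethynyltrimethylsilane
Product: 16 methyl (2S,6E,10E)-2,6,10-trimethyl-14-(trimethylsilyl)tetradeca-6,10-dien-13-ynoate
Conditions: CuI (cat.), NaI, K2CO3, DMF, rt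
Reagents that add atoms: none
Why: Copper-catalysed allyl–alkynyl coupling, in which the copper acetylide formed under carbonate base substitutes the primary allylic bromide at its unsubstituted terminus with retention of the (10E) alkene, should give the skipped enyne while the mild base leaves the ester and C2 untouched.

**Step 9**
Reactants: 16 methyl (2S,6E,10E)-2,6,10-trimethyl-14-(trimethylsilyl)tetradeca-6,10-dien-13-ynoate
Product: 17 methyl (2S,6E,10E)-2,6,10-trimethyltetradeca-6,10-dien-13-ynoate
Conditions: K2CO3, MeOH, 0 °C to rt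
Reagents that add atoms: none
Why: Methoxide-mediated protodesilylation of the alkynylsilane is fast under conditions too mild to isomerise the skipped enyne or to epimerise C2.

**Step 10**
Reactants: 17 methyl (2S,6E,10E)-2,6,10-trimethyltetradeca-6,10-dien-13-ynoate
Product: 19 methyl (2S,6E,10E,13E)-14-iodo-2,6,10-trimethyltetradeca-6,10,13-trienoate, via alkenylzirconocene chloride 18 (not isolated)
Conditions: Cp2Zr(H)Cl, THF, rt, dark; I2, THF, 0 °C
Reagents that add atoms: iodine, [I][I]
Why: Hydrozirconation of the terminal alkyne (syn addition with zirconium at the terminal carbon, much faster than reaction with trisubstituted alkenes or the ester) followed by iodinolysis with retention should give the (13E)-vinyl iodide.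

**Step 11**
Reactants: 19 methyl (2S,6E,10E,13E)-14-iodo-2,6,10-trimethyltetradeca-6,10,13-trienoate
Product: 20 (2S,6E,10E,13E)-14-iodo-2,6,10-trimethyltetradeca-6,10,13-trienoic acid
Conditions: LiOH, THF/MeOH/H2O, rt; then 1 M HCl to pH 3
Reagents that add atoms: lithium hydroxide LiOH, [Li+].[OH-]
Why: Ester saponification at room temperature leaves the vinyl iodide and the skipped diene intact and does not enolise the α-branched ester, so C2 should keep its (S) configuration.

**Step 12**
Reactants: 20 (2S,6E,10E,13E)-14-iodo-2,6,10-trimethyltetradeca-6,10,13-trienoic acid; 6 3-isopropoxy-4-[(methoxymethoxy)methyl]cyclobut-3-ene-1,2-dione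
Product: 23 (2S,6E,10E,13E)-14-[1-hydroxy-2-isopropoxy-3-[(methoxymethoxy)methyl]-4-oxocyclobut-2-en-1-yl]-2,6,10-trimethyltetradeca-6,10,13-trienoic acid, via lithium carboxylate 21 (not isolated), via vinyllithium carboxylate 22 (not isolated)
Conditions: MeLi (1.0 equiv), THF, −78 °C; t-BuLi (2 equiv), −78 °C; 6, THF, −78 °C; aq. NH4Cl, then NaH2PO4 buffer (pH about 5)
Reagents that add atoms: none
Why: MeLi first turns the acid into lithium carboxylate 21, the least electrophilic carboxyl derivative and slow to enolise at −78 °C, so that t-BuLi effects iodine–lithium exchange with retention of the (13E) geometry and vinyllithium 22 adds 1,2 to the ketone-like carbonyl of 6 next to the isopropoxy-bearing carbon, not to the vinylogous ester carbonyl (organolithium addition to a cyclobutenedione), the new carbinol centre being formed without control and destroyed in step 13.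

**Step 13**
Reactants: 23 (2S,6E,10E,13E)-14-[1-hydroxy-2-isopropoxy-3-[(methoxymethoxy)methyl]-4-oxocyclobut-2-en-1-yl]-2,6,10-trimethyltetradeca-6,10,13-trienoic acid
Product: 26 (2S,6E,10E)-12-[2,5-dihydroxy-4-isopropoxy-3-[(methoxymethoxy)methyl]phenyl]-2,6,10-trimethyldodeca-6,10-dienoic acid, via (Z)-dienylketene 24 (not isolated), via cyclohexa-2,4-dienone 25 (not isolated)
Conditions: toluene (degassed, 0.01 M), 110 °C, Ar
Reagents that add atoms: none
Why: This is a Moore rearrangement (thermal ring expansion of a 4-alkenyl-4-hydroxycyclobutenone): on heating, the bond between the carbonyl carbon and the carbinol carbon opens by 4π conrotatory electrocyclic cleavage to dienylketene 24. The donor hydroxyl rotates outward, which turns the alkenyl group inward, cis to the ketene, and keeps the hydroxyl away from the ketene carbon so that butenolide formation is avoided. The benzene ring then closes by a thermally allowed disrotatory 6π electrocyclisation joining the ketene carbon (future C6) to the β-carbon of the alkenyl group (future C1) to give cyclohexadienone 25, whose enolisation to the hydroquinone is driven by aromatisation. No stereocentre is created, since the carbinol carbon and the transient sp3 C1 of 25 both become aromatic carbons and C2 of the acid chain is remote and untouched. The substitution pattern (C3–OH from the carbinol, C4–O-iPr, C5–CH2OMOM, C6–OH from the carbonyl) is already fixed by the connectivity of 23, so the only selectivity needed is the outward rotation of the hydroxyl, which its donor character secures. The two chain alkenes and the carboxylic acid are spectators, and dilution with exclusion of oxygen should suppress intermolecular ketene capture and oxidation to the quinone.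

**Step 14**
Reactants: 26 (2S,6E,10E)-12-[2,5-dihydroxy-4-isopropoxy-3-[(methoxymethoxy)methyl]phenyl]-2,6,10-trimethyldodeca-6,10-dienoic acid
Product: 28 (2S,6E,10E)-12-[2,5-dihydroxy-3-(hydroxymethyl)-4-isopropoxyphenyl]-2,6,10-trimethyldodeca-6,10-dienoic acid, via N-(alkoxymethyl)bipyridinium triflate 27 (not isolated)
Conditions: TMSOTf, 2,2'-bipyridyl, CH2Cl2, 0 °C to rt, Ar; then H2O/THF, rt
Reagents that add atoms: none
Why: In this silyl triflate–bipyridyl cleavage of a MOM acetal the buffered silyl triflate activates the terminal methoxy oxygen and bipyridyl displaces it at the acetal carbon to give pyridinium salt 27 (phenols and acid being silylated transiently), which water hydrolyses under near-neutral conditions, so the benzylic C–O bond of the electron-rich ring should not be ionised and the alkenes see no strong acid.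

**Step 15**
Reactants: 28 (2S,6E,10E)-12-[2,5-dihydroxy-3-(hydroxymethyl)-4-isopropoxyphenyl]-2,6,10-trimethyldodeca-6,10-dienoic acid
Product: 30 (2S,6E,10E)-12-(3-formyl-2,5-dihydroxy-4-isopropoxyphenyl)-2,6,10-trimethyldodeca-6,10-dienoic acid, via formylquinone 29 (not isolated)
Conditions: Dess–Martin periodinane (3 equiv), CH2Cl2, 0 °C to rt; then aq. Na2S2O4, Et2O, rt
Reagents that add atoms: none
Why: Dess–Martin oxidation should take the hydroquinone to the quinone and the primary alcohol to the aldehyde without touching the isolated alkenes or the acid, and shaking crude formylquinone 29 with aqueous Na2S2O4 reduces only the quinone, returning a hydroquinone stabilised by the hydrogen-bonded ortho-formyl group.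

**Step 16**
Reactants: 30 (2S,6E,10E)-12-(3-formyl-2,5-dihydroxy-4-isopropoxyphenyl)-2,6,10-trimethyldodeca-6,10-dienoic acid
Product: 31 (2S,6E,10E)-12-(3-formyl-2,4,5-trihydroxyphenyl)-2,6,10-trimethyldodeca-6,10-dienoic acid
Conditions: BCl3, 2,6-di-tert-butylpyridine, CH2Cl2, −78 °C; aq. work-up under Ar
Reagents that add atoms: none
Why: In this chelation-assisted Lewis acid dealkylation BCl3 binds between the formyl oxygen and the adjacent isopropyl ether and chloride removes the secondary alkyl group at −78 °C, while the hindered pyridine traps the HCl released from the phenols and the acid so that the trisubstituted alkenes and the ortho-prenylphenol motif should not be protonated.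

**Compound list**

1 | diisopropyl squarate (3,4-diisopropoxycyclobut-3-ene-1,2-dione) | CC(C)OC1=C(OC(C)C)C(=O)C1=O | starting material
2 | tributyl[(methoxymethoxy)methyl]stannane | CCCC[Sn](CCCC)(CCCC)COCOC | starting material
3 | (methoxymethoxy)methyllithium | [Li]COCOC | intermediate
4 | lithium 2,3-diisopropoxy-1-[(methoxymethoxy)methyl]-4-oxocyclobut-2-en-1-olate (racemic) | [Li+].[O-]C1(COCOC)C(OC(C)C)=C(OC(C)C)C1=O | intermediate
5 | 2,3-diisopropoxy-1-[(methoxymethoxy)methyl]-4-oxocyclobut-2-en-1-yl trifluoroacetate (racemic) | COCOCC1(OC(=O)C(F)(F)F)C(OC(C)C)=C(OC(C)C)C1=O | intermediate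
6 | 3-isopropoxy-4-[(methoxymethoxy)methyl]cyclobut-3-ene-1,2-dione | COCOCC1=C(OC(C)C)C(=O)C1=O | intermediate
7 | (2E,6E)-farnesyl acetate | C/C(=C\COC(C)=O)CC/C=C(\C)CCC=C(C)C | starting material
8 | (2E,6E,10E)-12-hydroxy-3,7,11-trimethyldodeca-2,6,10-trien-1-yl acetate | C/C(=C\COC(C)=O)CC/C=C(\C)CC/C=C(\C)CO | intermediate
9 | (2E,6E,10E)-3,7,11-trimethyl-12-oxododeca-2,6,10-trien-1-yl acetate | C/C(=C\COC(C)=O)CC/C=C(\C)CC/C=C(\C)C=O | intermediate
10 | (2E,6E,10E)-12-acetoxy-2,6,10-trimethyldodeca-2,6,10-trienoic acid | C/C(=C\COC(C)=O)CC/C=C(\C)CC/C=C(\C)C(=O)O | intermediate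
11 | (2S,6E,10E)-12-acetoxy-2,6,10-trimethyldodeca-6,10-dienoic acid | C/C(=C\COC(C)=O)CC/C=C(\C)CCC[C@H](C)C(=O)O | intermediate
12 | methyl (2S,6E,10E)-12-acetoxy-2,6,10-trimethyldodeca-6,10-dienoate | C/C(=C\COC(C)=O)CC/C=C(\C)CCC[C@H](C)C(=O)OC | intermediate
13 | methyl (2S,6E,10E)-12-hydroxy-2,6,10-trimethyldodeca-6,10-dienoate | C/C(=C\CO)CC/C=C(\C)CCC[C@H](C)C(=O)OC | intermediate
14 | methyl (2S,6E,10E)-12-bromo-2,6,10-trimethyldodeca-6,10-dienoate | C/C(=C\CBr)CC/C=C(\C)CCC[C@H](C)C(=O)OC | intermediate
15 | ethynyltrimethylsilane | C#C[Si](C)(C)C | starting material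
16 | methyl (2S,6E,10E)-2,6,10-trimethyl-14-(trimethylsilyl)tetradeca-6,10-dien-13-ynoate | C/C(=C\CC#C[Si](C)(C)C)CC/C=C(\C)CCC[C@H](C)C(=O)OC | intermediate
17 | methyl (2S,6E,10E)-2,6,10-trimethyltetradeca-6,10-dien-13-ynoate | C/C(=C\CC#C)CC/C=C(\C)CCC[C@H](C)C(=O)OC | intermediate
18 | methyl (2S,6E,10E,13E)-14-[chlorobis(cyclopentadienyl)zirconio]-2,6,10-trimethyltetradeca-6,10,13-trienoate | C/C(=C\C/C=C/[Zr](Cl)(C1C=CC=C1)C1C=CC=C1)CC/C=C(\C)CCC[C@H](C)C(=O)OC | intermediate
19 | methyl (2S,6E,10E,13E)-14-iodo-2,6,10-trimethyltetradeca-6,10,13-trienoate | C/C(=C\C/C=C/I)CC/C=C(\C)CCC[C@H](C)C(=O)OC | intermediate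
20 | (2S,6E,10E,13E)-14-iodo-2,6,10-trimethyltetradeca-6,10,13-trienoic acid | C/C(=C\C/C=C/I)CC/C=C(\C)CCC[C@H](C)C(=O)O | intermediate
21 | lithium (2S,6E,10E,13E)-14-iodo-2,6,10-trimethyltetradeca-6,10,13-trienoate | C/C(=C\C/C=C/I)CC/C=C(\C)CCC[C@H](C)C(=O)[O-].[Li+] | intermediate
22 | lithium (2S,6E,10E,13E)-14-lithio-2,6,10-trimethyltetradeca-6,10,13-trienoate | C/C(=C\C/C=C/[Li])CC/C=C(\C)CCC[C@H](C)C(=O)[O-].[Li+] | intermediate
23 | (2S,6E,10E,13E)-14-[1-hydroxy-2-isopropoxy-3-[(methoxymethoxy)methyl]-4-oxocyclobut-2-en-1-yl]-2,6,10-trimethyltetradeca-6,10,13-trienoic acid (both carbinol epimers) | C/C(=C\C/C=C/C1(O)C(OC(C)C)=C(COCOC)C1=O)CC/C=C(\C)CCC[C@H](C)C(=O)O | intermediate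
24 | (Z)-dienylketene: (2S,6E,10E,13E,15Z)-15-hydroxy-16-isopropoxy-17-[(methoxymethoxy)methyl]-2,6,10-trimethyl-18-oxooctadeca-6,10,13,15,17-pentaenoic acid | O=C=C(COCOC)/C(OC(C)C)=C(O)\C=C\C/C=C(\C)CC/C=C(\C)CCC[C@H](C)C(=O)O | intermediate
25 | (2S,6E,10E)-12-[4-hydroxy-3-isopropoxy-2-[(methoxymethoxy)methyl]-1-oxocyclohexa-2,4-dien-6-yl]-2,6,10-trimethyldodeca-6,10-dienoic acid (ring sp3 carbon unspecified) | O=C1C(COCOC)=C(OC(C)C)C(O)=CC1C/C=C(\C)CC/C=C(\C)CCC[C@H](C)C(=O)O | intermediate
26 | (2S,6E,10E)-12-[2,5-dihydroxy-4-isopropoxy-3-[(methoxymethoxy)methyl]phenyl]-2,6,10-trimethyldodeca-6,10-dienoic acid | C/C(=C\Cc1cc(O)c(OC(C)C)c(COCOC)c1O)CC/C=C(\C)CCC[C@H](C)C(=O)O | intermediate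
27 | tris(trimethylsilyl) derivative of 26 in which the methoxy group is replaced by N-(2,2'-bipyridinium), triflate salt | C/C(=C\Cc1cc(O[Si](C)(C)C)c(OC(C)C)c(COC[n+]2ccccc2-c2ccccn2)c1O[Si](C)(C)C)CC/C=C(\C)CCC[C@H](C)C(=O)O[Si](C)(C)C.[O-]S(=O)(=O)C(F)(F)F | intermediate
28 | (2S,6E,10E)-12-[2,5-dihydroxy-3-(hydroxymethyl)-4-isopropoxyphenyl]-2,6,10-trimethyldodeca-6,10-dienoic acid | C/C(=C\Cc1cc(O)c(OC(C)C)c(CO)c1O)CC/C=C(\C)CCC[C@H](C)C(=O)O | intermediate
29 | (2S,6E,10E)-12-(5-formyl-4-isopropoxy-3,6-dioxocyclohexa-1,4-dien-1-yl)-2,6,10-trimethyldodeca-6,10-dienoic acid | C/C(=C\CC1=CC(=O)C(OC(C)C)=C(C=O)C1=O)CC/C=C(\C)CCC[C@H](C)C(=O)O | intermediate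
30 | (2S,6E,10E)-12-(3-formyl-2,5-dihydroxy-4-isopropoxyphenyl)-2,6,10-trimethyldodeca-6,10-dienoic acid | C/C(=C\Cc1cc(O)c(OC(C)C)c(C=O)c1O)CC/C=C(\C)CCC[C@H](C)C(=O)O | intermediate
31 | (2S,6E,10E)-12-(3-formyl-2,4,5-trihydroxyphenyl)-2,6,10-trimethyldodeca-6,10-dienoic acid (CNP0180353.1) | C/C(=C\Cc1cc(O)c(O)c(C=O)c1O)CC/C=C(\C)CCC[C@H](C)C(=O)O | target

**Step count**

Total: 16 steps. Longest linear sequence: 15 steps (steps 2–16, from farnesyl acetate 7 to 31); step 1 is a one-step branch that joins at step 12.

**Steps most likely to fail**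

Step 13 (key step). The free carboxylic acid may act as a proton source during heating and ionise the tertiary allylic carbinol with loss of isopropanol. Ring opening with the hydroxyl turned inward would let the carbinol oxygen capture the ketene and give a butenolide. The hydroquinone may also be oxidised by traces of air. The fallback sets out from 23: both acidic hydrogens are capped with N,O-bis(trimethylsilyl)acetamide to give the trimethylsilyl ester 4-(trimethylsilyloxy)cyclobutenone F1, whose silyl ether still rotates outward but cannot lactonise and whose acid is masked. The same thermolysis should give the mono-silylated hydroquinone silyl ester F2, and dilute aqueous citric acid in THF under argon removes both silyl groups, returning to the route at 26.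

Step 12. Aggregation or poor solubility of the lithium carboxylate at −78 °C may lead to incomplete iodine–lithium exchange, proton transfer to the vinyllithium, or attack of t-BuLi on the carboxylate. The fallback sets out from 20 and masks the carboxyl as a base-inert ortho ester. Esterification with (3-methyloxetan-3-yl)methanol (DCC, DMAP) gives the oxetanylmethyl ester F3, and catalytic BF3·OEt2 (CH2Cl2, −15 °C) rearranges it to the 4-methyl-2,6,7-trioxabicyclo[2.2.2]octane ortho ester F4. Exchange with t-BuLi and addition to 6 then give the ortho ester hydroxycyclobutenone F5, and thermolysis as in step 13 gives the ortho ester hydroquinone F6. Brief treatment with aqueous NaHSO4 in THF opens the ortho ester to the 3-hydroxy-2-(hydroxymethyl)-2-methylpropyl ester F7, and LiOH in degassed aqueous THF liberates the acid, returning to the route at 26.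

Step 14. The benzylic C–O bond of the very electron-rich ortho-hydroxybenzyl system may ionise instead of the acetal being cleaved, leading through an ortho-quinone methide to oligomers. The fallback sets out from 26: oxidation with Ag2O (Et2O, MgSO4) gives the isopropoxyquinone MOM ether F8, in which the ring is electron-poor and the CH2OMOM group behaves as an ordinary alkyl MOM ether. Aqueous HCl in THF, or HCl in isopropanol where exchange of the vinylogous ester is degenerate, then gives the hydroxymethylquinone F9. Dess–Martin oxidation of this alcohol gives formylquinone 29, where the route is rejoined before the Na2S2O4 reduction of step 15.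

**Further compounds**

F1 | step 13 | trimethylsilyl (2S,6E,10E,13E)-14-[2-isopropoxy-3-[(methoxymethoxy)methyl]-4-oxo-1-(trimethylsilyloxy)cyclobut-2-en-1-yl]-2,6,10-trimethyltetradeca-6,10,13-trienoate | C/C(=C\C/C=C/C1(O[Si](C)(C)C)C(OC(C)C)=C(COCOC)C1=O)CC/C=C(\C)CCC[C@H](C)C(=O)O[Si](C)(C)C
F2 | step 13 | trimethylsilyl (2S,6E,10E)-12-[2-hydroxy-4-isopropoxy-3-[(methoxymethoxy)methyl]-5-(trimethylsilyloxy)phenyl]-2,6,10-trimethyldodeca-6,10-dienoate | C/C(=C\Cc1cc(O[Si](C)(C)C)c(OC(C)C)c(COCOC)c1O)CC/C=C(\C)CCC[C@H](C)C(=O)O[Si](C)(C)C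
F3 | step 12 | (3-methyloxetan-3-yl)methyl (2S,6E,10E,13E)-14-iodo-2,6,10-trimethyltetradeca-6,10,13-trienoate | C/C(=C\C/C=C/I)CC/C=C(\C)CCC[C@H](C)C(=O)OCC1(C)COC1
F4 | step 12 | 1-[(2S,6E,10E,13E)-14-iodo-6,10-dimethyltetradeca-6,10,13-trien-2-yl]-4-methyl-2,6,7-trioxabicyclo[2.2.2]octane | C/C(=C\C/C=C/I)CC/C=C(\C)CCC[C@H](C)C12OCC(C)(CO1)CO2
F5 | step 12 | 4-hydroxy-3-isopropoxy-2-[(methoxymethoxy)methyl]-4-[(1E,4E,8E,13S)-4,8-dimethyl-13-(4-methyl-2,6,7-trioxabicyclo[2.2.2]octan-1-yl)tetradeca-1,4,8-trien-1-yl]cyclobut-2-en-1-one | C/C(=C\C/C=C/C1(O)C(OC(C)C)=C(COCOC)C1=O)CC/C=C(\C)CCC[C@H](C)C12OCC(C)(CO1)CO2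
F6 | step 12 | 2-[(2E,6E,11S)-3,7-dimethyl-11-(4-methyl-2,6,7-trioxabicyclo[2.2.2]octan-1-yl)dodeca-2,6-dien-1-yl]-5-isopropoxy-6-[(methoxymethoxy)methyl]benzene-1,4-diol | C/C(=C\Cc1cc(O)c(OC(C)C)c(COCOC)c1O)CC/C=C(\C)CCC[C@H](C)C12OCC(C)(CO1)CO2
F7 | step 12 | 3-hydroxy-2-(hydroxymethyl)-2-methylpropyl (2S,6E,10E)-12-[2,5-dihydroxy-4-isopropoxy-3-[(methoxymethoxy)methyl]phenyl]-2,6,10-trimethyldodeca-6,10-dienoate | C/C(=C\Cc1cc(O)c(OC(C)C)c(COCOC)c1O)CC/C=C(\C)CCC[C@H](C)C(=O)OCC(C)(CO)CO
F8 | step 14 | (2S,6E,10E)-12-[4-isopropoxy-5-[(methoxymethoxy)methyl]-3,6-dioxocyclohexa-1,4-dien-1-yl]-2,6,10-trimethyldodeca-6,10-dienoic acid | C/C(=C\CC1=CC(=O)C(OC(C)C)=C(COCOC)C1=O)CC/C=C(\C)CCC[C@H](C)C(=O)O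
F9 | step 14 | (2S,6E,10E)-12-[5-(hydroxymethyl)-4-isopropoxy-3,6-dioxocyclohexa-1,4-dien-1-yl]-2,6,10-trimethyldodeca-6,10-dienoic acid | C/C(=C\CC1=CC(=O)C(OC(C)C)=C(CO)C1=O)CC/C=C(\C)CCC[C@H](C)C(=O)O
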